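**Retrosynthetic overview**

1. Target 22 is the 9,9'-diacetate of (1S,2R,3R)-lyoniresinol. The acetates, the C9 oxygen (from CH2NO2) and the C7 hydroxyl (from OBn) are adjusted last, which leads back to nitro aldehyde 15.
2. Ring B is cut at C1–C2 and C3–C9. Ring C on C1 is a 4-hydroxy-3,5-dimethoxyphenyl group, so C1 can be the exocyclic carbon of a para-quinone methide. C9 on C3 is nitromethane added β to an enal whose carbonyl carbon becomes C9' on C2.
3. Cascade precursor 11 is an (E)-4-arylbut-2-enal on ring A with an ortho diarylmethyl methyl ether (latent C1). The enal comes from cross-metathesis of an allyl group, and the C1–C8a bond from aryllithium addition to silylated syringaldehyde.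
4. Rings A and C are bought as arenes (4-allyl-2,6-dimethoxyphenol, syringaldehyde). Ring B is the only ring formed, in step 8.

Key step: step 8

Remark on the chemistry: C1 is carried as a racemic methyl ether, not as a free carbinol. A hydroxyl there could add to the enal β-carbon in a six-membered oxa-Michael closure; the ether cannot, and the centre is erased on ionization.

**Route**

Step 1
Reactants: 1 4-allyl-2,6-dimethoxyphenol
Product: 2 5-allyl-2-(benzyloxy)-1,3-dimethoxybenzene
Conditions: BnBr, K2CO3, DMF, 50 °C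
Reagents that add atoms: benzyl bromide, BrCc1ccccc1
Why: Williamson ether synthesis on the phenoxide; the benzyl ether masks the future C7 hydroxyl of ring A until the final hydrogenolysis.

Step 2
Reactants: 2 5-allyl-2-(benzyloxy)-1,3-dimethoxybenzene
Product: 3 1-allyl-4-(benzyloxy)-2-bromo-3,5-dimethoxybenzene
Conditions: NBS (1.05 equiv), MeCN, 0 °C → rt, dark
Reagents that add atoms: N-bromosuccinimide, O=C1CCC(=O)N1Br
Why: Electrophilic aromatic bromination; the two free ring positions are equivalent and each is ortho and para to a methoxy group, so the ring should react well before the monosubstituted alkene.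

Step 3
Reactants: 4 syringaldehyde (4-hydroxy-3,5-dimethoxybenzaldehyde)
Product: 5 3,5-dimethoxy-4-(triisopropylsilyloxy)benzaldehyde
Conditions: TIPSCl, imidazole, DMF, rt
Reagents that add atoms: chlorotriisopropylsilane, CC(C)[Si](Cl)(C(C)C)C(C)C
Why: Silylation of the phenol (imidazole-promoted) gives an aryl silyl ether that tolerates organolithium, NaH and metathesis conditions and is later removed by fluoride alone.

Step 4
Reactants: 3 1-allyl-4-(benzyloxy)-2-bromo-3,5-dimethoxybenzene; 5 3,5-dimethoxy-4-(triisopropylsilyloxy)benzaldehyde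
Product: 7 [6-allyl-3-(benzyloxy)-2,4-dimethoxyphenyl][3,5-dimethoxy-4-(triisopropylsilyloxy)phenyl]methanol (racemic), via aryllithium 6 (not isolated)
Conditions: n-BuLi (1.05 equiv), THF, −78 °C; then 5, −78 → 0 °C; aq. NH4Cl
Reagents that add atoms: none
Why: Bromine–lithium exchange followed by 1,2-addition to a non-enolizable aldehyde forms the C1–C8a bond; the new carbinol centre is racemic and is erased in step 8.

Step 5
Reactants: 7 racemic diarylmethanol
Product: 8 1-allyl-4-(benzyloxy)-2-{[3,5-dimethoxy-4-(triisopropylsilyloxy)phenyl](methoxy)methyl}-3,5-dimethoxybenzene (racemic)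
Conditions: NaH, MeI, THF, 0 °C → rt
Reagents that add atoms: iodomethane, CI
Why: Williamson O-methylation of the alkoxide; the ether is still an ionizable leaving group at C1 but can no longer add to the enal made in step 6.

Step 6
Reactants: 8 allyl arene methyl ether; 9 (E)-crotonaldehyde
Product: 10 (E)-4-[4-(benzyloxy)-2-{[3,5-dimethoxy-4-(triisopropylsilyloxy)phenyl](methoxy)methyl}-3,5-dimethoxyphenyl]but-2-enal
Conditions: 9 (5 equiv), second-generation Grubbs catalyst (H2IMes)(PCy3)Cl2Ru=CHPh (5 mol %), 1,4-benzoquinone (10 mol %), CH2Cl2, 40 °C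
Reagents that add atoms: none
Why: Olefin cross-metathesis of a terminal allyl arene with an electron-poor partner should give the E enal with loss of propene, and benzoquinone suppresses hydride-mediated migration of the allyl double bond.

Step 7
Reactants: 10 silyl-protected enal
Product: 11 (E)-4-[4-(benzyloxy)-2-[(4-hydroxy-3,5-dimethoxyphenyl)(methoxy)methyl]-3,5-dimethoxyphenyl]but-2-enal
Conditions: Bu4NF, AcOH (1:1), THF, 0 °C
Reagents that add atoms: none
Why: Fluoride cleavage of the aryl silyl ether, buffered with acetic acid so that the γ-acidic enal is not exposed to a basic phenoxide or fluoride.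

Step 8
Reactants: 11 phenolic enal methyl ether; 12 nitromethane
Product: 15 (1S,2R,3R)-7-(benzyloxy)-1-(4-hydroxy-3,5-dimethoxyphenyl)-6,8-dimethoxy-3-(nitromethyl)-1,2,3,4-tetrahydronaphthalene-2-carbaldehyde, via Michael adduct 13 (not isolated), via quinone methide 14 (not isolated)
Conditions: 12 (5 equiv), (S)-α,α-diphenylprolinol trimethylsilyl ether (20 mol %), PhCO2H (20 mol %), MeOH, rt; evaporate; CH2Cl2 (0.02 M), CF3CO2H (0.5 equiv), 0 °C → rt; aq. NaHCO3
Reagents that add atoms: none
Why: Proposed new method: the (S)-amine turns enal 11 into an E-iminium ion with one face covered by the diphenyl(silyloxy)methyl group, nitronate adds to C3 from the free face (C3–C9 bond, closest known reaction the diarylprolinol silyl ether-catalysed Michael addition of nitromethane to enals), and aldehyde 13 remains in equilibrium with its enamine. CF3CO2H then ionizes the benzylic methyl ether, activated by both arenes and the para-hydroxyl of ring C, to quinone methide 14 or its O-protonated cation, and the enamine (or enol) carbon C2 adds to C1 with re-aromatization of ring C (C1–C2 bond); the closest known reactions are the enamine-catalysed 1,6-addition of aldehydes to para-quinone methides and the amine-catalysed SN1-type alpha-alkylation of aldehydes with benzhydryl cations, here intramolecular and coupled to the Michael step. Ring B closes in a 6-exo-trig mode, the C1=C bond of the quinone methide lying outside the new ring, through a half-chair. C3 (R) is set by the catalyst; C1 is set in the closure, where the nitromethyl arm on C3 is pseudo-equatorial and the flat dienone of ring C takes the pseudo-equatorial side as well, which makes C1 and C3 cis from either enamine face; C2, alpha to the aldehyde, epimerizes through enamine and enol to the isomer trans to both neighbours. The step needs nitronate to meet only the iminium ion and C1 to meet only C2: the methyl ether does not ionize in the weakly acidic methanol of the first stage (exchange with solvent is degenerate, and no free hydroxyl is present to add to the enal), excess nitromethane is removed before the acid is added, and under acid the CH2NO2 group is not nucleophilic, so C9 cannot compete for C1. Loss of C4–H to a dienamine is held back because the bulky ortho substituent twists ring A out of conjugation with a C3=C4 double bond.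

Step 9
Reactants: 15 nitro aldehyde
Product: 16 [(1S,2R,3R)-7-(benzyloxy)-1-(4-hydroxy-3,5-dimethoxyphenyl)-6,8-dimethoxy-3-(nitromethyl)-1,2,3,4-tetrahydronaphthalen-2-yl]methanol
Conditions: NaBH4, MeOH–THF, 0 °C; aq. NH4Cl
Reagents that add atoms: none
Why: Hydride reduction of the aldehyde leaves the nitro group untouched and removes the epimerizable position at C2, fixing the trans,trans arrangement.

Step 10
Reactants: 16 nitro alcohol
Product: 18 lactol formed from the C9 aldehyde and the C9' hydroxyl (anomer mixture; tetralin numbering 1S,2R,3R), via sodium nitronate 17 (not isolated)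
Conditions: NaOMe (2.2 equiv), MeOH, 0 °C; then into aq. TiCl3 (5 equiv), NH4OAc, pH 5–6, rt
Reagents that add atoms: water, O
Why: McMurry reductive Nef reaction, in which trivalent titanium reduces the nitronate to the imine that hydrolyses to the C9 aldehyde; the C9' hydroxyl traps it as the five-membered lactol, which limits enolization at C3 (whose trans arrangement is in any case the stable one).

Step 11
Reactants: 18 lactol
Product: 19 [(1S,2R,3R)-7-(benzyloxy)-1-(4-hydroxy-3,5-dimethoxyphenyl)-6,8-dimethoxy-1,2,3,4-tetrahydronaphthalene-2,3-diyl]dimethanol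
Conditions: NaBH4, MeOH, 0 °C → rt
Reagents that add atoms: none
Why: Hydride reduction of the lactol through its open hydroxy aldehyde form gives the 1,4-diol.

Step 12
Reactants: 19 phenolic diol
Product: 20 [(1S,2R,3R)-7-(benzyloxy)-1-[4-(benzyloxy)-3,5-dimethoxyphenyl]-6,8-dimethoxy-1,2,3,4-tetrahydronaphthalene-2,3-diyl]dimethanol
Conditions: BnBr (1.1 equiv), K2CO3, acetone, reflux
Reagents that add atoms: benzyl bromide, BrCc1ccccc1
Why: Williamson etherification selective for the phenol, since K2CO3 deprotonates the phenol but not the primary alcohols; this keeps the ring C hydroxyl out of the acetylation.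

Step 13
Reactants: 20 bis(benzyl ether) diol
Product: 21 [(1S,2R,3R)-7-(benzyloxy)-1-[4-(benzyloxy)-3,5-dimethoxyphenyl]-6,8-dimethoxy-1,2,3,4-tetrahydronaphthalene-2,3-diyl]bis(methylene) diacetate
Conditions: Ac2O, pyridine, DMAP (cat.), CH2Cl2, rt
Reagents that add atoms: acetic anhydride, CC(=O)OC(C)=O
Why: DMAP-catalysed acylation of the two primary alcohols, the only free hydroxyls left.

Step 14
Reactants: 21 bis(benzyl ether) diacetate
Product: 22 [(1S,2R,3R)-7-hydroxy-1-(4-hydroxy-3,5-dimethoxyphenyl)-6,8-dimethoxy-1,2,3,4-tetrahydronaphthalene-2,3-diyl]bis(methylene) diacetate (target)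
Conditions: H2 (1 atm), 10% Pd/C, EtOAc–MeOH, rt
Reagents that add atoms: none
Why: Hydrogenolysis of both aryl benzyl ethers; the acetates and the doubly benzylic C1–C bonds are not cleaved under these conditions.

**Compound list**

1 | 4-allyl-2,6-dimethoxyphenol | COc1cc(CC=C)cc(OC)c1O | starting material
2 | 5-allyl-2-(benzyloxy)-1,3-dimethoxybenzene | COc1cc(CC=C)cc(OC)c1OCc1ccccc1 | intermediate
3 | 1-allyl-4-(benzyloxy)-2-bromo-3,5-dimethoxybenzene | C=CCc1cc(OC)c(OCc2ccccc2)c(OC)c1Br | intermediate
4 | syringaldehyde (4-hydroxy-3,5-dimethoxybenzaldehyde) | COc1cc(C=O)cc(OC)c1O | starting material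
5 | 3,5-dimethoxy-4-(triisopropylsilyloxy)benzaldehyde | COc1cc(C=O)cc(OC)c1O[Si](C(C)C)(C(C)C)C(C)C | intermediate
6 | [6-allyl-3-(benzyloxy)-2,4-dimethoxyphenyl]lithium (not isolated) | C=CCc1cc(OC)c(OCc2ccccc2)c(OC)c1[Li] | intermediate
7 | [6-allyl-3-(benzyloxy)-2,4-dimethoxyphenyl][3,5-dimethoxy-4-(triisopropylsilyloxy)phenyl]methanol, racemic | C=CCc1cc(OC)c(OCc2ccccc2)c(OC)c1C(O)c1cc(OC)c(O[Si](C(C)C)(C(C)C)C(C)C)c(OC)c1 | intermediate
8 | methyl ether of 7, racemic | C=CCc1cc(OC)c(OCc2ccccc2)c(OC)c1C(OC)c1cc(OC)c(O[Si](C(C)C)(C(C)C)C(C)C)c(OC)c1 | intermediate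
9 | (E)-crotonaldehyde | C/C=C/C=O | starting material
10 | (E)-4-[4-(benzyloxy)-2-{[3,5-dimethoxy-4-(triisopropylsilyloxy)phenyl](methoxy)methyl}-3,5-dimethoxyphenyl]but-2-enal, racemic | O=C/C=C/Cc1cc(OC)c(OCc2ccccc2)c(OC)c1C(OC)c1cc(OC)c(O[Si](C(C)C)(C(C)C)C(C)C)c(OC)c1 | intermediate
11 | (E)-4-[4-(benzyloxy)-2-[(4-hydroxy-3,5-dimethoxyphenyl)(methoxy)methyl]-3,5-dimethoxyphenyl]but-2-enal, racemic at the ether carbon | COc1cc(C(OC)c2c(C/C=C/C=O)cc(OC)c(OCc3ccccc3)c2OC)cc(OC)c1O | intermediate
12 | nitromethane | C[N+](=O)[O-] | starting material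
13 | (3R)-4-[4-(benzyloxy)-2-[(4-hydroxy-3,5-dimethoxyphenyl)(methoxy)methyl]-3,5-dimethoxyphenyl]-3-(nitromethyl)butanal, mixture at the ether carbon (not isolated) | COc1cc(C(OC)c2c(C[C@@H](C[N+](=O)[O-])CC=O)cc(OC)c(OCc3ccccc3)c2OC)cc(OC)c1O | intermediate
14 | (3R)-4-[4-(benzyloxy)-2-[(3,5-dimethoxy-4-oxocyclohexa-2,5-dien-1-ylidene)methyl]-3,5-dimethoxyphenyl]-3-(nitromethyl)butanal (not isolated) | COC1=CC(=Cc2c(C[C@@H](C[N+](=O)[O-])CC=O)cc(OC)c(OCc3ccccc3)c2OC)C=C(OC)C1=O | intermediate
15 | (1S,2R,3R)-7-(benzyloxy)-1-(4-hydroxy-3,5-dimethoxyphenyl)-6,8-dimethoxy-3-(nitromethyl)-1,2,3,4-tetrahydronaphthalene-2-carbaldehyde | COc1cc([C@H]2c3c(cc(OC)c(OCc4ccccc4)c3OC)C[C@@H](C[N+](=O)[O-])[C@@H]2C=O)cc(OC)c1O | intermediate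
16 | [(1S,2R,3R)-7-(benzyloxy)-1-(4-hydroxy-3,5-dimethoxyphenyl)-6,8-dimethoxy-3-(nitromethyl)-1,2,3,4-tetrahydronaphthalen-2-yl]methanol | COc1cc([C@H]2c3c(cc(OC)c(OCc4ccccc4)c3OC)C[C@@H](C[N+](=O)[O-])[C@@H]2CO)cc(OC)c1O | intermediate
17 | sodium nitronate of 16, drawn as the mono-salt (not isolated) | [Na+].COc1cc([C@H]2c3c(cc(OC)c(OCc4ccccc4)c3OC)C[C@@H](C=[N+]([O-])[O-])[C@@H]2CO)cc(OC)c1O | intermediate
18 | lactol between C9 and the C9' oxygen (6-(benzyloxy)-4-(4-hydroxy-3,5-dimethoxyphenyl)-5,7-dimethoxy-1,3,3a,4,9,9a-hexahydronaphtho[2,3-c]furan-1-ol), anomer mixture, ring stereocentres as in 16 | COc1cc([C@H]2c3c(cc(OC)c(OCc4ccccc4)c3OC)C[C@@H](C(O)OC5)[C@@H]25)cc(OC)c1O | intermediate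
19 | [(1S,2R,3R)-7-(benzyloxy)-1-(4-hydroxy-3,5-dimethoxyphenyl)-6,8-dimethoxy-1,2,3,4-tetrahydronaphthalene-2,3-diyl]dimethanol | COc1cc([C@H]2c3c(cc(OC)c(OCc4ccccc4)c3OC)C[C@@H](CO)[C@@H]2CO)cc(OC)c1O | intermediate
20 | [(1S,2R,3R)-7-(benzyloxy)-1-[4-(benzyloxy)-3,5-dimethoxyphenyl]-6,8-dimethoxy-1,2,3,4-tetrahydronaphthalene-2,3-diyl]dimethanol | COc1cc([C@H]2c3c(cc(OC)c(OCc4ccccc4)c3OC)C[C@@H](CO)[C@@H]2CO)cc(OC)c1OCc1ccccc1 | intermediate
21 | diacetate of 20 | COc1cc([C@H]2c3c(cc(OC)c(OCc4ccccc4)c3OC)C[C@@H](COC(C)=O)[C@@H]2COC(C)=O)cc(OC)c1OCc1ccccc1 | intermediate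
22 | [(1S,2R,3R)-7-hydroxy-1-(4-hydroxy-3,5-dimethoxyphenyl)-6,8-dimethoxy-1,2,3,4-tetrahydronaphthalene-2,3-diyl]bis(methylene) diacetate | COc1cc([C@H]2c3c(cc(OC)c(O)c3OC)C[C@@H](COC(C)=O)[C@@H]2COC(C)=O)cc(OC)c1O | target

**Step count and risks**

Total steps: 14. Longest linear sequence: 13 (steps 1, 2 and 4–14 from compound 1).

Steps most likely to fail:

1. Step 8 (the proposed new method). Several processes could defeat it:
   - The ring C dienone may take the pseudo-axial side to avoid the peri methoxy group on C8, which would give the C1 epimer (C1 and C3 trans).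
   - The catalyst's preferred enamine face does not match a trans C2–C3 closure, so ring closure may be slow.
   - A slow closure leaves the quinone methide open to capture by C5–H of a second molecule or by the amine.
   - Equilibration at C2 may stop short.

   Fallback, from 4 back to 20: ring B would be closed at C1–C8a by the classical Friedel–Crafts lignan sequence.
   - Syringaldehyde 4 is benzylated (BnBr, K2CO3, DMF) to 4-(benzyloxy)-3,5-dimethoxybenzaldehyde F1, which is used twice.
   - Stobbe condensation of F1 with dimethyl succinate (NaOMe, MeOH, reflux) gives the (E)-benzylidenesuccinic half-ester F2.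
   - Hydrogenation with a cationic monovalent rhodium catalyst [Rh(cod)(bisphosphine)]BF4 (for example Et-DuPhos, in the ligand antipode that delivers the R acid) gives the (R)-benzylsuccinic half-ester F3.
   - Reduction of the ester in the presence of the carboxylate salt (KOH, then CaCl2/NaBH4, EtOH) and acidification closes the (R)-β-benzyl-γ-butyrolactone F4.
   - Its lithium enolate (LiN(SiMe3)2, THF, −78 °C) adds to a second portion of F1 to give the trans aldol adduct F5 as a carbinol mixture.
   - CF3CO2H in CH2Cl2 ionizes the carbinol, and ring A attacks C1 to give the trans,trans aryltetralin lactone F6.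
   - LiAlH4 in THF reduces F6 to diol 20, and steps 13 and 14 follow.

2. Step 10. The nitronate may be reprotonated instead of reduced, the reduction may stall at the oxime or run on to the amine, and the aldehyde may suffer under the titanium conditions.

   Fallback, from 16 back to 18: the conversion is split into two known operations. The nitro group is reduced to the aldoxime F7 with SnCl2, PhSH and Et3N in MeCN. The oxime is then exchanged onto formaldehyde (aq. HCHO, dilute HCl, THF), which releases the C9 aldehyde as lactol 18.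

3. Step 6. A ruthenium hydride may move the allyl double bond into conjugation with ring A, the bulky ortho substituent may slow the metathesis, and homodimerization may compete.

   Fallback, from 8 back to 10: the allyl group is cleaved to the arylacetaldehyde F8 (OsO4 cat., NaIO4, 2,6-lutidine, dioxane–H2O). F8 is then homologated by Wittig reaction with (triphenylphosphoranylidene)acetaldehyde, Ph3P=CHCHO, in toluene at 80 °C to give E enal 10.

**Further compounds**

F1 | step 8 | 4-(benzyloxy)-3,5-dimethoxybenzaldehyde | COc1cc(C=O)cc(OC)c1OCc1ccccc1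
F2 | step 8 | (E)-4-[4-(benzyloxy)-3,5-dimethoxyphenyl]-3-(methoxycarbonyl)but-3-enoic acid | COC(=O)/C(CC(=O)O)=C/c1cc(OC)c(OCc2ccccc2)c(OC)c1
F3 | step 8 | (R)-3-[4-(benzyloxy)-3,5-dimethoxybenzyl]-4-methoxy-4-oxobutanoic acid | OC(=O)C[C@@H](Cc1cc(OC)c(OCc2ccccc2)c(OC)c1)C(=O)OC
F4 | step 8 | (R)-4-[4-(benzyloxy)-3,5-dimethoxybenzyl]dihydrofuran-2(3H)-one | O=C1C[C@@H](Cc2cc(OC)c(OCc3ccccc3)c(OC)c2)CO1
F5 | step 8 | (3S,4R)-trans-4-[4-(benzyloxy)-3,5-dimethoxybenzyl]-3-{[4-(benzyloxy)-3,5-dimethoxyphenyl](hydroxy)methyl}dihydrofuran-2(3H)-one, carbinol mixture | O=C1OC[C@H](Cc2cc(OC)c(OCc3ccccc3)c(OC)c2)[C@H]1C(O)c1cc(OC)c(OCc2ccccc2)c(OC)c1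
F6 | step 8 | trans,trans aryltetralin lactone (carbonyl on C2, OCH2 on C3; tetralin numbering 1S,2R,3R), 7-(benzyloxy)-9-[4-(benzyloxy)-3,5-dimethoxyphenyl]-6,8-dimethoxy-3a,4,9,9a-tetrahydronaphtho[2,3-c]furan-1(3H)-one | COc1cc([C@H]2c3c(cc(OC)c(OCc4ccccc4)c3OC)C[C@@H](COC5=O)[C@@H]25)cc(OC)c1OCc1ccccc1
F7 | step 10 | C9 aldoxime of the (1S,2R,3R) hydroxymethyl tetralin, E/Z mixture | COc1cc([C@H]2c3c(cc(OC)c(OCc4ccccc4)c3OC)C[C@@H](C=NO)[C@@H]2CO)cc(OC)c1O
F8 | step 6 | 2-[4-(benzyloxy)-2-{[3,5-dimethoxy-4-(triisopropylsilyloxy)phenyl](methoxy)methyl}-3,5-dimethoxyphenyl]acetaldehyde, racemic | O=CCc1cc(OC)c(OCc2ccccc2)c(OC)c1C(OC)c1cc(OC)c(O[Si](C(C)C)(C(C)C)C(C)C)c(OC)c1
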